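**Retrosynthetic overview**
1. Isogoiazensolide ⇐ methacryloylation of the C8 hydroxyl and removal of a C5 silyl ether from the 8‑hydroxy tricycle.
2. Ten‑membered carbocycle ⇐ C7–C8 bond by a ring‑closing Nozaki–Hiyama (Barbier‑type) allylation. A 3‑(bromomethyl)butenolide becomes an allylchromium reagent (β‑acylvinyl anion, homoenolate‑type) that attacks the C8 aldehyde through the normally electrophilic butenolide β‑carbon C7; this sets C7 and C8 and unveils the α‑methylene lactone.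
3. C5–C6 ⇐ enantioselective anti vinylogous Mukaiyama aldol of a 2‑silyloxyfuran with a 2‑(furanonyl)acrolein (sets C5 and C6).
4. Acrolein ⇐ formylation/Mannich methylenation of the 5‑methyl group of (R)‑2‑allyl‑2,5‑dimethylfuran‑3(2H)‑one; C10 ⇐ palladium‑catalysed asymmetric allylation of 2,5‑dimethylfuran‑3(2H)‑one (allyl = masked C8 aldehyde).
5. Ring order: furanone (bought) → butenolide (from furan‑3‑ylmethanol) → ten‑membered carbocycle with the α‑methylene‑γ‑lactone last.

Assumption: furanoheliangolide numbering is used (C1 ketone, C2=C3 enol ether, C4(=C15H2), C5 carbinol, C6 lactone oxygen, C7, C8 ester, C9, C10 bearing CH3‑14 and the ether oxygen to C3, C11(=C13H2), C12 lactone carbonyl); the target is (5R,6S,7R,8S,10R).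

**Route**

Step 1
Reactants: 1 2,5-dimethylfuran-3(2H)-one (racemic)
Product: 2 (2R)-2,5-dimethyl-2-(prop-2-en-1-yl)furan-3(2H)-one
Conditions: allyl methyl carbonate (1.2 equiv), Pd2(dba)3 (2.5 mol%, zerovalent palladium), (1R,2R)-N,N′-bis[2-(diphenylphosphino)benzoyl]cyclohexane-1,2-diamine (7.5 mol%), toluene, 0 °C
Reagents that add atoms: allyl methyl carbonate (C=CCOC(=O)OC)
Why: Tsuji–Trost asymmetric allylic alkylation in which methoxide from the carbonate converts racemic 1 into the planar aromatic 3‑oxidofuran, whose soft C2 terminus attacks the chiral π‑allylpalladium complex so that the ligand sets the quaternary C10 centre as R (any O‑allyl ether re‑ionises and funnels to the C‑allyl product; the antipodal ligand is used if the observed sense is opposite).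

Step 2
Reactants: 2 (2R)-2,5-dimethyl-2-(prop-2-en-1-yl)furan-3(2H)-one
Product: 6 2-[(5R)-5-methyl-4-oxo-5-(prop-2-en-1-yl)-4,5-dihydrofuran-2-yl]prop-2-enal, via lithium dienolate 3 (not isolated), via formyl compound 4 (not isolated), via Mannich base 5 (not isolated)
Conditions: LiN(iPr)2 (1.1 equiv), THF, −78 °C; HCO2CH2CF3 (1.2 equiv), −78 °C; [CH2=NMe2]I (1.5 equiv), −78 °C to rt; Et3N (cat.), 35 °C; cold aq. NaHCO3, product used at once
Reagents that add atoms: 2,2,2-trifluoroethyl formate (O=COCC(F)(F)F); N,N-dimethylmethyleneiminium iodide (C=[N+](C)C.[I-])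
Why: Kinetic γ‑deprotonation of the vinylogous 5‑methyl group gives the extended dienolate, which undergoes Claisen‑type formylation; the resulting vinylogous β‑keto‑aldehyde enolate is then aminomethylated at C4 (Mannich reaction) and loses dimethylamine by E1cB elimination to give the 2‑substituted acrolein, with no new stereocentre and the quaternary C10 untouched.

Step 3
Reactants: 7 furan-3-ylmethanol
Product: 10 3-(hydroxymethyl)furan-2(5H)-one, via dilithiated furan 8 (not isolated), via furylborate 9 (not isolated)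
Conditions: n-BuLi (2.2 equiv), THF, −78 to 0 °C; B(OMe)3, −78 °C; 30% H2O2, AcOH, 0 °C
Reagents that add atoms: hydrogen peroxide (OO)
Why: Alkoxide‑directed ortho‑lithiation at C2, borylation and oxidative deboronation give the 2‑hydroxyfuran, which tautomerises to the conjugated butenolide; no stereocentre is involved.

Step 4
Reactants: 10 3-(hydroxymethyl)furan-2(5H)-one
Product: 11 trimethyl[(3-{[(trimethylsilyl)oxy]methyl}furan-2-yl)oxy]silane
Conditions: Me3SiCl (2.3 equiv), Et3N (2.6 equiv), Et2O/MeCN, 0 °C to rt; distilled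
Reagents that add atoms: chlorotrimethylsilane (C[Si](C)(C)Cl)
Why: Soft enolisation with O‑silylation (triethylamine removes the γ‑proton as the lactone oxygen is silylated) gives the aromatic 2‑silyloxyfuran, and the primary alcohol is silylated at the same time; a silyloxy group at C13 is too poor a leaving group to be lost from the dienol ether.

Step 5
Reactants: 6 2-[(5R)-5-methyl-4-oxo-5-(prop-2-en-1-yl)-4,5-dihydrofuran-2-yl]prop-2-enal; 11 trimethyl[(3-{[(trimethylsilyl)oxy]methyl}furan-2-yl)oxy]silane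
Product: 13 (5S)-5-{(1R)-1-hydroxy-2-[(5R)-5-methyl-4-oxo-5-(prop-2-en-1-yl)-4,5-dihydrofuran-2-yl]prop-2-en-1-yl}-3-(hydroxymethyl)furan-2(5H)-one, via trichlorosilyl aldolate 12 (not isolated)
Conditions: SiCl4 (1.2 equiv), (S,S)-4,4′-[pentane-1,5-diylbis(methylimino)]bis(3,5-dimethyl-4,5-dihydro-3H-dinaphtho[2,1-d:1′,2′-f][1,3,2]diazaphosphepine 4-oxide) (5 mol%), iPr2NEt (10 mol%), CH2Cl2, −78 °C; aq. NaHCO3/KF
Reagents that add atoms: none
Why: Vinylogous Mukaiyama aldol reaction in which the chiral phosphoramide‑bound trichlorosilyl cation activates the conjugated aldehyde and exposes its Si face to C5 of the silyloxyfuran in an open transition state, giving the 5,1′‑anti adduct with C5 R and C6 S under catalyst control (the remote C10 centre exerts no influence), both silyl groups being lost on work‑up.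

Step 6
Reactants: 13 (5S)-5-{(1R)-1-hydroxy-2-[(5R)-5-methyl-4-oxo-5-(prop-2-en-1-yl)-4,5-dihydrofuran-2-yl]prop-2-en-1-yl}-3-(hydroxymethyl)furan-2(5H)-one
Product: 14 (5S)-3-(bromomethyl)-5-{(1R)-1-hydroxy-2-[(5R)-5-methyl-4-oxo-5-(prop-2-en-1-yl)-4,5-dihydrofuran-2-yl]prop-2-en-1-yl}furan-2(5H)-one
Conditions: CBr4 (1.1 equiv), PPh3 (1.1 equiv, slow addition), CH2Cl2, −40 °C
Reagents that add atoms: carbon tetrabromide (BrC(Br)(Br)Br)
Why: Appel reaction in which the unhindered primary allylic hydroxyl is activated in preference to the hindered secondary one at low temperature and displaced by bromide, leaving all stereocentres untouched.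

Step 7
Reactants: 14 (5S)-3-(bromomethyl)-5-{(1R)-1-hydroxy-2-[(5R)-5-methyl-4-oxo-5-(prop-2-en-1-yl)-4,5-dihydrofuran-2-yl]prop-2-en-1-yl}furan-2(5H)-one
Product: 15 (5S)-3-(bromomethyl)-5-{(1R)-1-[(tert-butyldimethylsilyl)oxy]-2-[(5R)-5-methyl-4-oxo-5-(prop-2-en-1-yl)-4,5-dihydrofuran-2-yl]prop-2-en-1-yl}furan-2(5H)-one
Conditions: TBSOTf (1.3 equiv), 2,6-lutidine (2 equiv), CH2Cl2, −78 °C
Reagents that add atoms: tert-butyldimethylsilyl triflate (CC(C)(C)[Si](C)(C)OS(=O)(=O)C(F)(F)F)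
Why: Silyl ether formation masks the C5 hydroxyl so that the C8 hydroxyl formed in step 9 is the only one acylated later, the hindered weak base at −78 °C leaving the allylic bromide and the butenolide γ‑proton alone.

Step 8
Reactants: 15 (5S)-3-(bromomethyl)-5-{(1R)-1-[(tert-butyldimethylsilyl)oxy]-2-[(5R)-5-methyl-4-oxo-5-(prop-2-en-1-yl)-4,5-dihydrofuran-2-yl]prop-2-en-1-yl}furan-2(5H)-one
Product: 17 (5S)-3-(bromomethyl)-5-{(1R)-1-[(tert-butyldimethylsilyl)oxy]-2-[(5R)-5-methyl-4-oxo-5-(2-oxoethyl)-4,5-dihydrofuran-2-yl]prop-2-en-1-yl}furan-2(5H)-one, via vicinal diol 16 (not isolated)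
Conditions: OsO4 (2 mol%), NaIO4 (4 equiv), 2,6-lutidine (2 equiv), dioxane/H2O 3:1, rt; crude product used at once
Reagents that add atoms: osmium tetroxide (O=[Os](=O)(=O)=O), re-oxidised by sodium periodate ([Na+].[O-]I(=O)(=O)=O)
Why: Lemieux–Johnson cleavage in which electrophilic OsO4 dihydroxylates only the isolated monosubstituted alkene (the other three C=C bonds are conjugated with carbonyl groups and deactivated) and periodate cleaves the diol, so that the β‑alkoxy aldehyde, which would open the furanone by retro‑oxa‑Michael reaction under base, is formed near neutrality with no stereocentre affected.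

Step 9
Reactants: 17 (5S)-3-(bromomethyl)-5-{(1R)-1-[(tert-butyldimethylsilyl)oxy]-2-[(5R)-5-methyl-4-oxo-5-(2-oxoethyl)-4,5-dihydrofuran-2-yl]prop-2-en-1-yl}furan-2(5H)-one
Product: 19 (5R,6S,7R,8S,10R)-5-[(tert-butyldimethylsilyl)oxy]-8-hydroxy-1-oxo-3,10-epoxygermacra-2,4(15),11(13)-trien-12,6-olide, via allylchromium species 18 (not isolated)
Conditions: CrCl2 (6 equiv), THF, rt, syringe-pump addition of 17 over 12 h to 1 mM; aq. NH4Cl
Reagents that add atoms: none
Why: Nozaki–Hiyama (Barbier‑type) allylation used as the ring closure, in which two equivalents of divalent chromium turn the allylic bromide into an allylchromium species of trivalent chromium (a β‑acylvinyl‑anion, homoenolate‑type nucleophile whose reacting γ‑carbon is the normally electrophilic butenolide β‑carbon C7) that adds to the C8 aldehyde through a chair Zimmerman–Traxler transition state on the ring face anti to the C6 side chain (trans 6,7‑fusion, C7 R) with the aldehyde chain equatorial (the ring‑locked E‑type allyl unit therefore gives the 7,8‑anti carbinol, C8 S), while allylic transposition unveils the C11(13) methylidene.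

Step 10
Reactants: 19 (5R,6S,7R,8S,10R)-5-[(tert-butyldimethylsilyl)oxy]-8-hydroxy-1-oxo-3,10-epoxygermacra-2,4(15),11(13)-trien-12,6-olide
Product: 20 (5R,6S,7R,8S,10R)-5-[(tert-butyldimethylsilyl)oxy]-8-[(2-methylprop-2-enoyl)oxy]-1-oxo-3,10-epoxygermacra-2,4(15),11(13)-trien-12,6-olide
Conditions: methacrylic anhydride (3 equiv), Et3N, 4-(dimethylamino)pyridine (0.2 equiv), CH2Cl2, 0 °C to rt
Reagents that add atoms: methacrylic anhydride (CC(=C)C(=O)OC(=O)C(C)=C)
Why: Nucleophilic‑catalysed (Steglich‑type) acylation of the only free hydroxyl proceeds with retention at C8, the silyl ether at C5 securing site selectivity.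

Step 11
Reactants: 20 (5R,6S,7R,8S,10R)-5-[(tert-butyldimethylsilyl)oxy]-8-[(2-methylprop-2-enoyl)oxy]-1-oxo-3,10-epoxygermacra-2,4(15),11(13)-trien-12,6-olide
Product: 21 isogoiazensolide [(5R,6S,7R,8S,10R)-5-hydroxy-8-[(2-methylprop-2-enoyl)oxy]-1-oxo-3,10-epoxygermacra-2,4(15),11(13)-trien-12,6-olide]
Conditions: HF·pyridine, THF/pyridine, 0 °C to rt
Reagents that add atoms: none
Why: Fluoride‑mediated desilylation under buffered, non‑basic conditions frees the C5 hydroxyl without touching the methacrylate, the α‑methylene lactone or the furanone and without changing any stereocentre.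

**Compound list**
1 | 2,5-dimethylfuran-3(2H)-one (racemic) | CC1=CC(=O)C(C)O1 | starting material
2 | (2R)-2,5-dimethyl-2-(prop-2-en-1-yl)furan-3(2H)-one | C=CC[C@@]1(C)OC(C)=CC1=O | intermediate
3 | lithium (2R)-2-methyl-5-methylidene-2-(prop-2-en-1-yl)-2,5-dihydrofuran-3-olate | C=CC[C@@]1(C)OC(=C)C=C1O[Li] | intermediate (not isolated)
4 | [(5R)-5-methyl-4-oxo-5-(prop-2-en-1-yl)-4,5-dihydrofuran-2-yl]acetaldehyde (formed as its lithium enolate) | C=CC[C@@]1(C)OC(CC=O)=CC1=O | intermediate (not isolated)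
5 | 3-(dimethylamino)-2-[(5R)-5-methyl-4-oxo-5-(prop-2-en-1-yl)-4,5-dihydrofuran-2-yl]propanal (both C2 epimers) | C=CC[C@@]1(C)OC(C(CN(C)C)C=O)=CC1=O | intermediate (not isolated)
6 | 2-[(5R)-5-methyl-4-oxo-5-(prop-2-en-1-yl)-4,5-dihydrofuran-2-yl]prop-2-enal | C=CC[C@@]1(C)OC(C(=C)C=O)=CC1=O | intermediate
7 | furan-3-ylmethanol | OCc1ccoc1 | starting material
8 | lithium (2-lithiofuran-3-yl)methanolate | [Li]OCc1ccoc1[Li] | intermediate (not isolated)
9 | lithium trimethoxy{3-[(lithiooxy)methyl]furan-2-yl}borate | CO[B-](OC)(OC)c1occc1CO[Li].[Li+] | intermediate (not isolated)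
10 | 3-(hydroxymethyl)furan-2(5H)-one | O=C1OCC=C1CO | intermediate
11 | trimethyl[(3-{[(trimethylsilyl)oxy]methyl}furan-2-yl)oxy]silane | C[Si](C)(C)OCc1ccoc1O[Si](C)(C)C | intermediate
12 | (5S)-5-{(1R)-2-[(5R)-5-methyl-4-oxo-5-(prop-2-en-1-yl)-4,5-dihydrofuran-2-yl]-1-[(trichlorosilyl)oxy]prop-2-en-1-yl}-3-{[(trimethylsilyl)oxy]methyl}furan-2(5H)-one | C=CC[C@@]1(C)OC(=CC1=O)C(=C)[C@@H](O[Si](Cl)(Cl)Cl)[C@H]1OC(=O)C(CO[Si](C)(C)C)=C1 | intermediate (not isolated)
13 | (5S)-5-{(1R)-1-hydroxy-2-[(5R)-5-methyl-4-oxo-5-(prop-2-en-1-yl)-4,5-dihydrofuran-2-yl]prop-2-en-1-yl}-3-(hydroxymethyl)furan-2(5H)-one | C=CC[C@@]1(C)OC(=CC1=O)C(=C)[C@@H](O)[C@H]1OC(=O)C(CO)=C1 | intermediate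
14 | (5S)-3-(bromomethyl)-5-{(1R)-1-hydroxy-2-[(5R)-5-methyl-4-oxo-5-(prop-2-en-1-yl)-4,5-dihydrofuran-2-yl]prop-2-en-1-yl}furan-2(5H)-one | C=CC[C@@]1(C)OC(=CC1=O)C(=C)[C@@H](O)[C@H]1OC(=O)C(CBr)=C1 | intermediate
15 | (5S)-3-(bromomethyl)-5-{(1R)-1-[(tert-butyldimethylsilyl)oxy]-2-[(5R)-5-methyl-4-oxo-5-(prop-2-en-1-yl)-4,5-dihydrofuran-2-yl]prop-2-en-1-yl}furan-2(5H)-one | C=CC[C@@]1(C)OC(=CC1=O)C(=C)[C@@H](O[Si](C)(C)C(C)(C)C)[C@H]1OC(=O)C(CBr)=C1 | intermediate
16 | (5S)-3-(bromomethyl)-5-{(1R)-1-[(tert-butyldimethylsilyl)oxy]-2-[(5R)-5-(2,3-dihydroxypropyl)-5-methyl-4-oxo-4,5-dihydrofuran-2-yl]prop-2-en-1-yl}furan-2(5H)-one (both carbinol epimers) | OCC(O)C[C@@]1(C)OC(=CC1=O)C(=C)[C@@H](O[Si](C)(C)C(C)(C)C)[C@H]1OC(=O)C(CBr)=C1 | intermediate (not isolated)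
17 | (5S)-3-(bromomethyl)-5-{(1R)-1-[(tert-butyldimethylsilyl)oxy]-2-[(5R)-5-methyl-4-oxo-5-(2-oxoethyl)-4,5-dihydrofuran-2-yl]prop-2-en-1-yl}furan-2(5H)-one | O=CC[C@@]1(C)OC(=CC1=O)C(=C)[C@@H](O[Si](C)(C)C(C)(C)C)[C@H]1OC(=O)C(CBr)=C1 | intermediate
18 | dichloro{[(5S)-5-{(1R)-1-[(tert-butyldimethylsilyl)oxy]-2-[(5R)-5-methyl-4-oxo-5-(2-oxoethyl)-4,5-dihydrofuran-2-yl]prop-2-en-1-yl}-2-oxo-2,5-dihydrofuran-3-yl]methyl}chromium (allylchromium species of trivalent chromium) | O=CC[C@@]1(C)OC(=CC1=O)C(=C)[C@@H](O[Si](C)(C)C(C)(C)C)[C@H]1OC(=O)C(C[Cr](Cl)Cl)=C1 | intermediate (not isolated)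
19 | (5R,6S,7R,8S,10R)-5-[(tert-butyldimethylsilyl)oxy]-8-hydroxy-1-oxo-3,10-epoxygermacra-2,4(15),11(13)-trien-12,6-olide | O[C@H]1C[C@@]2(C)OC(=CC2=O)C(=C)[C@@H](O[Si](C)(C)C(C)(C)C)[C@H]2OC(=O)C(=C)[C@@H]21 | intermediate
20 | (5R,6S,7R,8S,10R)-5-[(tert-butyldimethylsilyl)oxy]-8-[(2-methylprop-2-enoyl)oxy]-1-oxo-3,10-epoxygermacra-2,4(15),11(13)-trien-12,6-olide | C=C(C)C(=O)O[C@H]1C[C@@]2(C)OC(=CC2=O)C(=C)[C@@H](O[Si](C)(C)C(C)(C)C)[C@H]2OC(=O)C(=C)[C@@H]21 | intermediate
21 | isogoiazensolide, (5R,6S,7R,8S,10R)-5-hydroxy-8-[(2-methylprop-2-enoyl)oxy]-1-oxo-3,10-epoxygermacra-2,4(15),11(13)-trien-12,6-olide | C=C(C)C(=O)O[C@H]1C[C@@]2(C)OC(=CC2=O)C(=C)[C@@H](O)[C@H]2OC(=O)C(=C)[C@@H]21 | target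

**Summary**
Total step count: 11 (steps 3 and 4 build the silyloxyfuran arm). Longest linear sequence: 9 (steps 1, 2, 5, 6, 7, 8, 9, 10, 11).

**Steps most likely to fail, with fallbacks**

Step 9 (ring‑closing allylation). The nine‑atom tether may force the aldehyde chain axial in the transition state and give the wrong C8 configuration; oligomerisation or closure on the other face of C7 would have no remedy here. The fallback sets out from 17 and comes back at 20. If cyclisation under the same conditions gives mainly the C8 epimer (5R,6S,7R,8R,10R)-5-[(tert-butyldimethylsilyl)oxy]-8-hydroxy-1-oxo-3,10-epoxygermacra-2,4(15),11(13)-trien-12,6-olide F1, the retentive acylation of step 10 is replaced by a Mitsunobu esterification (methacrylic acid, PPh3, diisopropyl azodicarboxylate, toluene, 0 °C), which installs the methacrylate with inversion at C8 and delivers 20 directly.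

Step 5 (aldol on the doubly activated acrolein 6). Compound 6 may polymerise or take the nucleophile at C15 instead of at the aldehyde. The fallback sets out from 4 (isolated by quenching step 2 with aq. NH4Cl before the iminium salt is added) and comes back at 13.
- C‑Methylation (MeI, K2CO3, acetone) gives 2-[(5R)-5-methyl-4-oxo-5-(prop-2-en-1-yl)-4,5-dihydrofuran-2-yl]propanal F2.
- Selenenylation (PhSeCl, pyridine, CH2Cl2) gives the non‑enolisable, non‑conjugated aldehyde 2-[(5R)-5-methyl-4-oxo-5-(prop-2-en-1-yl)-4,5-dihydrofuran-2-yl]-2-(phenylselanyl)propanal F3, a stable masked form of 6.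
- Its anti‑selective vinylogous Mukaiyama aldol with 11 (trans-N,N′-bis(3,5-di-tert-butylsalicylidene)cyclohexane-1,2-diaminochromium chloride 5 mol%, its handedness selected for the (S)-carbinol, with iPrOH, CH2Cl2, −20 °C, dilute acid work‑up) gives (5S)-5-{(1S)-1-hydroxy-2-[(5R)-5-methyl-4-oxo-5-(prop-2-en-1-yl)-4,5-dihydrofuran-2-yl]-2-(phenylselanyl)propyl}-3-(hydroxymethyl)furan-2(5H)-one F4. The carbinol has the same spatial arrangement as in 13; its descriptor is S only because selenium changes the priorities.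
- H2O2/pyridine (0 °C to rt) oxidises F4 to the selenoxide (5S)-5-{(1S)-1-hydroxy-2-[(5R)-5-methyl-4-oxo-5-(prop-2-en-1-yl)-4,5-dihydrofuran-2-yl]-2-(phenylseleninyl)propyl}-3-(hydroxymethyl)furan-2(5H)-one F5, which undergoes syn‑elimination towards the methyl group (away from the carbinol) and so unveils the C4(15) methylidene of 13.

Step 8 (oxidative cleavage). Osmium may also attack the C4(15) alkene, and the allylic bromide must survive aqueous lutidine. The fallback sets out from 15 and comes back at 17. Peracid epoxidation (mCPBA, NaHCO3, CH2Cl2, rt) touches only the non‑conjugated terminal alkene and gives (5S)-3-(bromomethyl)-5-{(1R)-1-[(tert-butyldimethylsilyl)oxy]-2-[(5R)-5-methyl-5-(oxiran-2-ylmethyl)-4-oxo-4,5-dihydrofuran-2-yl]prop-2-en-1-yl}furan-2(5H)-one F6. Periodic acid (H5IO6, THF/H2O, 0 °C) then opens the epoxide to diol 16 and cleaves it to 17 under acidic conditions, without osmium and without amine.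

**Further compounds**
F1 | step 9 | (5R,6S,7R,8R,10R)-5-[(tert-butyldimethylsilyl)oxy]-8-hydroxy-1-oxo-3,10-epoxygermacra-2,4(15),11(13)-trien-12,6-olide | O[C@@H]1C[C@@]2(C)OC(=CC2=O)C(=C)[C@@H](O[Si](C)(C)C(C)(C)C)[C@H]2OC(=O)C(=C)[C@@H]21
F2 | step 5 | 2-[(5R)-5-methyl-4-oxo-5-(prop-2-en-1-yl)-4,5-dihydrofuran-2-yl]propanal (both C2 epimers) | C=CC[C@@]1(C)OC(C(C)C=O)=CC1=O
F3 | step 5 | 2-[(5R)-5-methyl-4-oxo-5-(prop-2-en-1-yl)-4,5-dihydrofuran-2-yl]-2-(phenylselanyl)propanal (both C2 epimers) | C=CC[C@@]1(C)OC(C(C)([Se]c2ccccc2)C=O)=CC1=O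
F4 | step 5 | (5S)-5-{(1S)-1-hydroxy-2-[(5R)-5-methyl-4-oxo-5-(prop-2-en-1-yl)-4,5-dihydrofuran-2-yl]-2-(phenylselanyl)propyl}-3-(hydroxymethyl)furan-2(5H)-one (both C2′ epimers) | C=CC[C@@]1(C)OC(=CC1=O)C(C)([Se]c1ccccc1)[C@@H](O)[C@H]1OC(=O)C(CO)=C1
F5 | step 5 | (5S)-5-{(1S)-1-hydroxy-2-[(5R)-5-methyl-4-oxo-5-(prop-2-en-1-yl)-4,5-dihydrofuran-2-yl]-2-(phenylseleninyl)propyl}-3-(hydroxymethyl)furan-2(5H)-one (not isolated) | C=CC[C@@]1(C)OC(=CC1=O)C(C)([Se](=O)c1ccccc1)[C@@H](O)[C@H]1OC(=O)C(CO)=C1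
F6 | step 8 | (5S)-3-(bromomethyl)-5-{(1R)-1-[(tert-butyldimethylsilyl)oxy]-2-[(5R)-5-methyl-5-(oxiran-2-ylmethyl)-4-oxo-4,5-dihydrofuran-2-yl]prop-2-en-1-yl}furan-2(5H)-one (both epoxide epimers) | O1CC1C[C@@]1(C)OC(=CC1=O)C(=C)[C@@H](O[Si](C)(C)C(C)(C)C)[C@H]1OC(=O)C(CBr)=C1
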